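**Retrosynthetic overview**
- Rings: A = dibromopyrrole, B = five-membered lactam, C = piperidine, D = 2-aminoimidazoline. The strategy rests on the carbon shared by rings B, C and D: it carries the lactam N, the pyrrole N and a ring guanidine NH, so it is a carboxyl-level carbon, and its only carbon neighbour is the ketone-level carbinolamine carbon C(OH)(N) of rings C and D. The pair is an α-keto acid in disguise.
- Last disconnection: the CH2 next to the lactam N is drawn back to CH–CO2H (radical decarboxylation). The chain is then L-glutamate, and its carboxyl steers the two stereocentres before it is removed.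
- Key disconnection: the three C–N bonds at the triamino carbon and the C–N bond at the carbinolamine carbon are cut together, giving guanidine and an open-chain α-keto tris(methylthio) orthoester. Forward, ring C closes first (amide N), then ring D (guanidine N), then ring B (pyrrolide N).
- The keto orthoester is cut at the ketone C–C bond into lithiated tris(methylthio)methane and the γ-Weinreb amide of N-acylated glutamate. The amide bond is made first, so a free amine never meets the ketone (it would close to a 1-pyrroline).

Key step: step 4

Remark: guanidine is used as the free base (titrated DMF solution liberated beforehand from its hydrochloride), and the α-carboxyl is carried as the tert-butyl ester, which resists free guanidine and the lithium reagent and is later removed by acid instead of hydroxide.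

**Step 1**
Reactants: 1 L-glutamic acid 1-tert-butyl ester; 2 2,2,2-trichloro-1-(4,5-dibromo-1H-pyrrol-2-yl)ethan-1-one
Product: 3 (S)-5-tert-butoxy-4-[(4,5-dibromo-1H-pyrrole-2-carbonyl)amino]-5-oxopentanoic acid
Conditions: Et3N (2.2 equiv), DMF, rt, 16 h; aq. citric acid work-up
Reagents that add atoms: none
Why: Haloform-type aminolysis of a trichloromethyl ketone, in which the free α-amine attacks the activated ketone and the trichloromethyl group leaves as chloroform, while the carboxylate, the tert-butyl ester and the stereocentre are untouched.

**Step 2**
Reactants: 3 (S)-5-tert-butoxy-4-[(4,5-dibromo-1H-pyrrole-2-carbonyl)amino]-5-oxopentanoic acid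
Product: 4 tert-butyl (S)-2-[(4,5-dibromo-1H-pyrrole-2-carbonyl)amino]-5-[methoxy(methyl)amino]-5-oxopentanoate
Conditions: MeNH(OMe)·HCl (1.3 equiv), EDC·HCl (1.3 equiv), HOBt (0.2 equiv), N-methylmorpholine (2.6 equiv), CH2Cl2, 0 °C to rt
Reagents that add atoms: N,O-dimethylhydroxylamine hydrochloride, CNOC.Cl
Why: Carbodiimide amide coupling (Weinreb amide formation) at the only free carboxyl, which is remote from the α-centre, so racemisation through an oxazolone is not possible.

**Step 3**
Reactants: 4 tert-butyl (S)-2-[(4,5-dibromo-1H-pyrrole-2-carbonyl)amino]-5-[methoxy(methyl)amino]-5-oxopentanoate; 5 tris(methylthio)methane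
Product: 6 tert-butyl (S)-2-[(4,5-dibromo-1H-pyrrole-2-carbonyl)amino]-5-oxo-6,6,6-tris(methylthio)hexanoate
Conditions: 5 (3.5 equiv), n-BuLi (3.3 equiv), THF, −78 °C, 30 min; then 4 in THF, −78 °C, 2 h; AcOH in THF at −78 °C
Reagents that add atoms: none
Why: Weinreb ketone synthesis with a lithiated trithioorthoformate, in which two equivalents of the reagent remove the pyrrole and amide NH protons (the amidate shields the α-CH and the tert-butyl ester), the third adds to the Weinreb amide, and the chelated tetrahedral adduct holds until the acidic quench, so over-addition should not occur; all n-BuLi is consumed before 4 is added, so the C–Br bonds see no alkyllithium.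

**Step 4**
Reactants: 6 tert-butyl (S)-2-[(4,5-dibromo-1H-pyrrole-2-carbonyl)amino]-5-oxo-6,6,6-tris(methylthio)hexanoate; 7 guanidine
Product: 11 tert-butyl ester of the tetracycle (CO2t-Bu on the carbon next to the lactam N; S at that carbon; R at the carbinolamine carbon; S at the triamino carbon), via bis(methylthio)piperidinone 8 (not isolated), via guanidine carbinolamine 9 (not isolated), via methylthio aminoimidazoline 10 (not isolated)
Conditions: dimethyl(methylthio)sulfonium tetrafluoroborate (1.1 equiv), 2,6-di-tert-butyl-4-methylpyridine (1.2 equiv), CH2Cl2, −20 to 0 °C; solvent exchanged to MeCN/DMF, 7 (4.5 equiv), −20 °C, 1 h; then AgOSO2CF3 (2.3 equiv), −20 °C to rt, dark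
Reagents that add atoms: none
Why: Proposed new method: the sulfonium salt methylthiolates one sulfur of the orthoester, dimethyl disulfide leaves and the α-acyl bis(methylthio)carbenium ion is taken by the amide nitrogen (6-exo-trig, ring C, 8); guanidine then adds reversibly to the activated ketone (9) and, because the sulfonium salt would sulfenylate free guanidine, the remaining two methylthio groups are removed by the thiophilic silver salt under base, the pendant guanidine nitrogen closing ring D (5-exo-trig onto the N-acyl thionium ion, 10) and the pyrrolide nitrogen closing ring B (5-exo-trig onto the cyclic N-acylamidinium carbon). The closest known reactions are sulfonium-promoted amide/thionium cyclisations of dithioacetals, silver- or mercury-assisted replacement of S-methyl by nitrogen in isothioureas and N,S-acetals, and base-induced attack of a pyrrolide nitrogen on a 2-aminoimidazolinium carbon; three such exchanges in a row on one trithioorthoester carbon are without precedent. The step needs three different nitrogens each to bond once to the same carbon: ring size decides the order (only the amide N reaches the first cation through a six-membered ring), and N- instead of C3-attack of the ambident pyrrole is secured by closing ring B on the pyrrolide under base, not under acid. The carbinolamine carbon is formed reversibly and is fixed only when ring D closes, and ring D can only be cis-fused to ring C, so the two new centres arise as a pair. Their sense relative to the glutamate centre should follow from A(1,3) strain between the tert-butyl ester and the N-acyl carbonyl, which holds the ester axial, so that the guanidine nitrogen takes the axial position at the triamino carbon on the same face of the chair (2,6-cis), giving R at the carbinolamine carbon and S at the triamino carbon. If the sense proves opposite, the enantiomer of 1 is used.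

**Step 5**
Reactants: 11 tert-butyl ester of the tetracycle
Product: 12 tetracyclic carboxylic acid as its guanidinium trifluoroacetate (same three configurations as 11)
Conditions: CF3CO2H/CH2Cl2 (1:2), anisole (5 equiv), 0 °C to rt; evaporate, triturate with Et2O
Reagents that add atoms: trifluoroacetic acid, OC(=O)C(F)(F)F
Why: Acidolysis of a tert-butyl ester with loss of 2-methylpropene; the protonated guanidine cannot push out a substituent at either aminal carbon, so both centres should hold, and epimerisation at the carboxyl-bearing carbon would not matter because that centre is removed later.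

**Step 6**
Reactants: 12 tetracyclic carboxylic acid trifluoroacetate
Product: 13 N-(acyloxy)phthalimide ester of 12, as its guanidinium trifluoroacetate
Conditions: N-hydroxyphthalimide (1.2 equiv), N,N'-diisopropylcarbodiimide (1.2 equiv), DMF, 0 °C to rt, no added base; precipitate with Et2O
Reagents that add atoms: N-hydroxyphthalimide, ON1C(=O)c2ccccc2C1=O
Why: Carbodiimide esterification gives the redox-active ester, and keeping the guanidine protonated as its trifluoroacetate prevents it from being acylated.

**Step 7**
Reactants: 13 N-(acyloxy)phthalimide ester trifluoroacetate
Product: 14 target, the tetracycle with CH2 next to the lactam N (R at the carbinolamine carbon, S at the triamino carbon)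
Conditions: Ru(bpy)3Cl2 (2 mol %), diethyl 2,6-dimethyl-1,4-dihydropyridine-3,5-dicarboxylate (1.5 equiv), t-BuSH (0.5 equiv), DMF, blue LEDs (450 nm), rt; then aq. Na2CO3
Reagents that add atoms: none
Why: Photoredox decarboxylative reduction of an N-(acyloxy)phthalimide (single-electron reduction, loss of phthalimide anion and CO2, hydrogen-atom transfer from the thiol to the α-amido radical) replaces CO2H by H; the carbon becomes CH2, so no stereochemistry is at stake, and the aryl bromides lie beyond the reducing power of the catalyst.

**Compound list**
1 | L-glutamic acid 1-tert-butyl ester | CC(C)(C)OC(=O)[C@@H](N)CCC(=O)O | starting material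
2 | 2,2,2-trichloro-1-(4,5-dibromo-1H-pyrrol-2-yl)ethan-1-one | O=C(c1cc(Br)c(Br)[nH]1)C(Cl)(Cl)Cl | starting material
3 | (S)-5-tert-butoxy-4-[(4,5-dibromo-1H-pyrrole-2-carbonyl)amino]-5-oxopentanoic acid | CC(C)(C)OC(=O)[C@H](CCC(=O)O)NC(=O)c1cc(Br)c(Br)[nH]1 | intermediate
4 | tert-butyl (S)-2-[(4,5-dibromo-1H-pyrrole-2-carbonyl)amino]-5-[methoxy(methyl)amino]-5-oxopentanoate | CC(C)(C)OC(=O)[C@H](CCC(=O)N(C)OC)NC(=O)c1cc(Br)c(Br)[nH]1 | intermediate
5 | tris(methylthio)methane | CSC(SC)SC | starting material
6 | tert-butyl (S)-2-[(4,5-dibromo-1H-pyrrole-2-carbonyl)amino]-5-oxo-6,6,6-tris(methylthio)hexanoate (key-step precursor) | CC(C)(C)OC(=O)[C@H](CCC(=O)C(SC)(SC)SC)NC(=O)c1cc(Br)c(Br)[nH]1 | intermediate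
7 | guanidine (free base) | NC(N)=N | starting material
8 | tert-butyl (S)-1-(4,5-dibromo-1H-pyrrole-2-carbonyl)-6,6-bis(methylthio)-5-oxopiperidine-2-carboxylate (ring C closed) | CC(C)(C)OC(=O)[C@@H]1CCC(=O)C(SC)(SC)N1C(=O)c1cc(Br)c(Br)[nH]1 | intermediate
9 | tert-butyl (2S)-5-guanidino-5-hydroxy-1-(4,5-dibromo-1H-pyrrole-2-carbonyl)-6,6-bis(methylthio)piperidine-2-carboxylate (both epimers at the carbinolamine carbon, interconverting) | NC(=N)NC1(O)CC[C@@H](C(=O)OC(C)(C)C)N(C(=O)c2cc(Br)c(Br)[nH]2)C1(SC)SC | intermediate
10 | ring C/D bicycle: 2-aminoimidazoline cis-fused to the piperidine on the face of the ester; the former orthoester carbon carries SMe, the ring guanidine NH and the N-acyl piperidine N; pyrrole NH free | NC1=N[C@@]2(O)CC[C@@H](C(=O)OC(C)(C)C)N(C(=O)c3cc(Br)c(Br)[nH]3)[C@@]2(SC)N1 | intermediate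
11 | tert-butyl ester of the tetracycle (key-step product; S at the ester carbon, R at the carbinolamine carbon, S at the triamino carbon) | NC1=N[C@@]2(O)CC[C@@H](C(=O)OC(C)(C)C)N3C(=O)c4cc(Br)c(Br)n4[C@@]32N1 | intermediate
12 | tetracyclic carboxylic acid, guanidinium trifluoroacetate | NC1=[NH+][C@@]2(O)CC[C@@H](C(=O)O)N3C(=O)c4cc(Br)c(Br)n4[C@@]32N1.[O-]C(=O)C(F)(F)F | intermediate
13 | N-(acyloxy)phthalimide ester of the tetracyclic acid, guanidinium trifluoroacetate | NC1=[NH+][C@@]2(O)CC[C@@H](C(=O)ON5C(=O)c6ccccc6C5=O)N3C(=O)c4cc(Br)c(Br)n4[C@@]32N1.[O-]C(=O)C(F)(F)F | intermediate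
14 | target (R at the carbinolamine carbon, S at the triamino carbon) | NC1=N[C@@]2(O)CCCN3C(=O)c4cc(Br)c(Br)n4[C@@]32N1 | target

**Total step count:** 7
**Longest linear sequence:** 7 steps (from 1)

**Steps most likely to fail**

1. Step 4 (proposed method). What may go wrong:
 - The first carbenium ion may be lost to adventitious water.
 - Guanidine may fragment the keto piperidinone instead of adding to it.
 - The silver-assisted exchanges may stall after one methylthio group.
 - The closure may take the face opposite to the ester.

 The fallback builds the same bonds one at a time by known reaction types and makes ring D as a urea first. It sets out from 6 and comes back at 11. The sulfonium salt alone (1.1 equiv, CH2Cl2) closes ring C, and bis(methylthio)piperidinone 8 is isolated. AgOSO2CF3 with Cs2CO3 in MeCN removes one methylthio group and the pyrrolide nitrogen closes ring B, giving the tricyclic methylthio ketone F1 (mixture at the thio carbon). Urea with AgOSO2CF3 and i-Pr2NEt in DMF adds to the ketone and displaces the last methylthio group (amidoalkylation of urea by the N-acyliminium ion) to give the cyclic urea F2, the oxygen analogue of 11, with the two centres set by the same A(1,3) argument. O-Ethylation with triethyloxonium tetrafluoroborate gives the O-ethyl isourea F3, and NH3 in MeOH exchanges ethoxy for NH2 to give 11.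

2. Step 3. What may go wrong: the dilithiated substrate may precipitate at −78 °C so that addition is incomplete, the lithium reagent may break down before it adds, or it may attack the ester. The fallback changes the electrophile from a Weinreb amide to an activated lactam. It sets out from 3 and comes back at 6. EDC·HCl with DMAP in CH2Cl2 closes the amide nitrogen onto the activated γ-carboxyl to give the N-acyl pyroglutamate F4. NaH (1 equiv, THF) then removes the pyrrole NH, which deactivates the exocyclic carbonyl, and lithiated 5 (1.2 equiv, −78 °C) opens the lactam at the ring carbonyl to give 6 after an acetic acid quench.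

3. Step 6. What may go wrong: the ring guanidine nitrogen on the same face may be acylated by the activated carboxyl (bridged lactam), or the active ester may hydrolyse during isolation. The fallback avoids any activated ester. It sets out from 12 and comes back at 14, and it makes no new compound (F0). Direct photocatalytic hydrodecarboxylation is used: 9-mesityl-10-methylacridinium tetrafluoroborate (5 mol %), diphenyl disulfide (10 mol %), 2,6-lutidine, CF3CH2OH, blue LEDs. The excited acridinium oxidises the carboxylate, CO2 is lost, and thiophenol formed in the flask gives the hydrogen atom to the α-amido radical.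

**Further compounds**
F1 | step 4 | tert-butyl ester of the ring A/B/C tricycle with a ketone at the future carbinolamine carbon and SMe at the future triamino carbon (S at the ester carbon, mixture at the thio carbon) | CC(C)(C)OC(=O)[C@@H]1CCC(=O)C2(SC)N1C(=O)c1cc(Br)c(Br)n12
F2 | step 4 | cyclic urea analogue of 11 (imidazolidin-2-one in place of the 2-aminoimidazoline) | O=C1N[C@@]2(O)CC[C@@H](C(=O)OC(C)(C)C)N3C(=O)c4cc(Br)c(Br)n4[C@@]32N1
F3 | step 4 | O-ethyl isourea of F2 | CCOC1=N[C@@]2(O)CC[C@@H](C(=O)OC(C)(C)C)N3C(=O)c4cc(Br)c(Br)n4[C@@]32N1
F4 | step 3 | tert-butyl (S)-1-(4,5-dibromo-1H-pyrrole-2-carbonyl)-5-oxopyrrolidine-2-carboxylate | CC(C)(C)OC(=O)[C@@H]1CCC(=O)N1C(=O)c1cc(Br)c(Br)[nH]1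
F0 | step 6 | none | none
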